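The synthesis rests on cutting ring C at O1–C2 and C4–C4a (flavanone numbering), a [3+3] union of a phenol with a C2–C3–C4 unit. The key step exploits the hidden β-aryloxy acid in ring C (O1 on C2 is β to the C4 carbonyl) and the threefold-symmetric oxygenation of ring A. The phenoxide of 3,5-bis(methoxymethoxy)phenol opens a strained (R)-4-aryl-β-lactone at its benzylic carbon with inversion, setting C2 as S. The carboxylate released is activated in the same flask to acylate the ortho carbon and close ring C. The lactone, which looks nothing like a flavanone, comes from an asymmetric ketene–aldehyde cycloaddition.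

Key step: step 4

Assumption: O-trimethylsilylquinine is taken as the pseudoenantiomer that delivers the (R)-lactone; if the sense of induction is the opposite, O-trimethylsilylquinidine takes its place with no other change.

Step 1
Reactants: 1 3,5-dibromo-4-methoxybenzaldehyde; 2 tributyl(3-methylbut-2-en-1-yl)stannane
Product: 3 4-methoxy-3,5-bis(3-methylbut-2-en-1-yl)benzaldehyde
Conditions: 2 (2.4 equiv), Pd(PPh3)4 (5 mol %), DMF, 100 °C
Reagents that add atoms: none
Why: Twofold Stille coupling in which zerovalent palladium inserts into each C–Br bond of the electron-poor ring and the prenylstannane should transfer its allyl group through the tin-bearing carbon, giving the linear prenyl arene while the aldehyde is left untouched.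

Step 2
Reactants: 3 4-methoxy-3,5-bis(3-methylbut-2-en-1-yl)benzaldehyde; 4 acetyl chloride
Product: 6 (R)-4-[4-methoxy-3,5-bis(3-methylbut-2-en-1-yl)phenyl]oxetan-2-one, via ketene 5 (not isolated)
Conditions: O-trimethylsilylquinine (10 mol %), LiClO4, i-Pr2NEt, CH2Cl2/Et2O, −78 °C, slow addition of 4
Reagents that add atoms: none
Why: Acyl halide–aldehyde cyclocondensation (formal ketene–aldehyde [2+2] cycloaddition) in which i-Pr2NEt converts 4 into ketene 5, the alkaloid adds to it to form a chiral ammonium enolate, and this adds to the LiClO4-activated aldehyde on the face left open by the catalyst and lactonises with catalyst release, which sets the lactone stereocenter as R.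

Step 3
Reactants: 7 phloroglucinol (benzene-1,3,5-triol)
Product: 8 3,5-bis(methoxymethoxy)phenol
Conditions: MOMCl (2.0 equiv), i-Pr2NEt, DMF, 0 °C to rt; chromatography
Reagents that add atoms: chloromethyl methyl ether, COCCl
Why: Williamson-type O-alkylation of equivalent phenolic hydroxyls with a hard alkoxymethyl chloride, so two equivalents of reagent should give the bis-ether as the main component of a statistical mixture from which the mono- and tris-ethers are removed.

Step 4
Reactants: 6 (R)-4-[4-methoxy-3,5-bis(3-methylbut-2-en-1-yl)phenyl]oxetan-2-one; 8 3,5-bis(methoxymethoxy)phenol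
Product: 11 (2S)-5,7-bis(methoxymethoxy)-2-[4-methoxy-3,5-bis(3-methylbut-2-en-1-yl)phenyl]chroman-4-one, via sodium carboxylate 9 (not isolated), via mixed trifluoroacetic anhydride 10 (not isolated)
Conditions: 8, NaH (1.0 equiv), 15-crown-5, THF, 0 °C; add 6, 0 °C to rt; then TFAA (2.5 equiv), CH2Cl2, 0 °C
Reagents that add atoms: none
Why: The sodium phenoxide of 8 attacks the benzylic carbon of lactone 6 in an SN2 alkyl–oxygen cleavage driven by release of the four-membered ring strain (the known opening of β-lactones by aryloxides to 3-aryloxy acids), which forms O1–C2 and gives carboxylate 9; TFAA then turns 9 into mixed anhydride 10, which acylates the ring carbon ortho to the new ether oxygen (the known Friedel–Crafts cyclisation of 3-aryloxypropanoic acids to chroman-4-ones) and forms C4–C4a. Ring C closes as a six-membered ring by 6-exo-trig attack of the arene carbon on the acyl carbon. The only stereocenter, C2, is transferred and not created: backside attack inverts the (R)-lactone carbon to the (S)-ether, and nothing later touches it. Attack at the alkyl and not the acyl carbon is needed and is secured by the soft, weakly basic aryloxide, since acyl attack gives an aryl ester aldolate that is expected to revert to the lactone whereas carboxylate formation is irreversible. O-alkylation over C-alkylation is favoured by the crown-separated sodium ion pair in THF. The site of acylation is fixed by ring A itself, because both carbons ortho to O1 are equivalent and each is ortho or para to all three oxygens, while the third CH cannot be reached by the tether.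

Step 5
Reactants: 11 (2S)-5,7-bis(methoxymethoxy)-2-[4-methoxy-3,5-bis(3-methylbut-2-en-1-yl)phenyl]chroman-4-one
Product: 12 (2S)-5,7-dihydroxy-2-[4-methoxy-3,5-bis(3-methylbut-2-en-1-yl)phenyl]chroman-4-one (target)
Conditions: 3 M HCl, MeOH, 45 °C
Reagents that add atoms: none
Why: Acid-catalysed acetal exchange with methanol removes both MOM ethers; the medium is never basic, so the retro-oxa-Michael opening that racemises 5-hydroxyflavanones is avoided, and the prenyl groups flank a methyl ether and not a phenol, so acid-induced chroman formation is not available.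

Compound list
1 | 3,5-dibromo-4-methoxybenzaldehyde | COc1c(Br)cc(C=O)cc1Br | starting material
2 | tributyl(3-methylbut-2-en-1-yl)stannane | CCCC[Sn](CCCC)(CCCC)CC=C(C)C | starting material
3 | 4-methoxy-3,5-bis(3-methylbut-2-en-1-yl)benzaldehyde | COc1c(CC=C(C)C)cc(C=O)cc1CC=C(C)C | intermediate
4 | acetyl chloride | CC(Cl)=O | starting material
5 | ketene | C=C=O | intermediate
6 | (R)-4-[4-methoxy-3,5-bis(3-methylbut-2-en-1-yl)phenyl]oxetan-2-one | O=C1C[C@H](c2cc(CC=C(C)C)c(OC)c(CC=C(C)C)c2)O1 | intermediate
7 | phloroglucinol (benzene-1,3,5-triol) | Oc1cc(O)cc(O)c1 | starting material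
8 | 3,5-bis(methoxymethoxy)phenol | COCOc1cc(O)cc(OCOC)c1 | intermediate
9 | sodium (S)-3-[3,5-bis(methoxymethoxy)phenoxy]-3-[4-methoxy-3,5-bis(3-methylbut-2-en-1-yl)phenyl]propanoate | [Na+].[O-]C(=O)C[C@H](Oc1cc(OCOC)cc(OCOC)c1)c1cc(CC=C(C)C)c(OC)c(CC=C(C)C)c1 | intermediate
10 | (S)-3-[3,5-bis(methoxymethoxy)phenoxy]-3-[4-methoxy-3,5-bis(3-methylbut-2-en-1-yl)phenyl]propanoic trifluoroacetic anhydride | FC(F)(F)C(=O)OC(=O)C[C@H](Oc1cc(OCOC)cc(OCOC)c1)c1cc(CC=C(C)C)c(OC)c(CC=C(C)C)c1 | intermediate
11 | (2S)-5,7-bis(methoxymethoxy)-2-[4-methoxy-3,5-bis(3-methylbut-2-en-1-yl)phenyl]chroman-4-one | COc1c(CC=C(C)C)cc([C@@H]2CC(=O)c3c(OCOC)cc(OCOC)cc3O2)cc1CC=C(C)C | intermediate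
12 | (2S)-5,7-dihydroxy-2-[4-methoxy-3,5-bis(3-methylbut-2-en-1-yl)phenyl]chroman-4-one | COc1c(CC=C(C)C)cc([C@@H]2CC(=O)c3c(O)cc(O)cc3O2)cc1CC=C(C)C | target

Total step count: 5. Longest linear sequence: 4 steps (steps 1, 2, 4 and 5); step 3 is a one-step side branch.

Steps most likely to fail

Step 4. Several processes could undermine it:
- The aryloxide may act as a base and open the lactone by elimination to the cinnamate.
- The benzylic carbon may ionise and erode the configuration.
- In the acylation stage, the acid set free may cleave a MOM ether or add to a prenyl alkene.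

The fallback sets out from 6 and returns at 11. It forms O1–C2 by a redox condensation on an alcohol instead of by lactone opening, and separates the two bond formations. Lactone 6 is opened at the acyl carbon with retention (cat. K2CO3, MeOH, 0 °C) to methyl (R)-3-hydroxy-3-[4-methoxy-3,5-bis(3-methylbut-2-en-1-yl)phenyl]propanoate F1. A Mitsunobu reaction of F1 with phenol 8 (PPh3, DIAD, toluene, 0 °C) should give, with inversion, methyl (S)-3-[3,5-bis(methoxymethoxy)phenoxy]-3-[4-methoxy-3,5-bis(3-methylbut-2-en-1-yl)phenyl]propanoate F2. Saponification (LiOH, THF/H2O, rt) gives (S)-3-[3,5-bis(methoxymethoxy)phenoxy]-3-[4-methoxy-3,5-bis(3-methylbut-2-en-1-yl)phenyl]propanoic acid F3. The purified acid is cyclised by intramolecular Friedel–Crafts acylation (TFAA, CH2Cl2, 0 °C) to 11.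

Step 2. The electron-rich aryl aldehyde may add too slowly to the ammonium enolate, so that ketene dimerisation takes over. Facial selectivity may be poor, and the benzylic lactone may lose CO2 on handling. The fallback sets out from 3 and returns at 6. It sets the stereocenter by ketone reduction instead of by cycloaddition:
- Roskamp homologation of 3 (ethyl diazoacetate, cat. SnCl2, CH2Cl2, rt) gives ethyl 3-[4-methoxy-3,5-bis(3-methylbut-2-en-1-yl)phenyl]-3-oxopropanoate F4.
- Asymmetric transfer hydrogenation (RuCl(p-cymene)[(R,R)-TsDPEN], HCO2H/Et3N, rt) should give ethyl (R)-3-hydroxy-3-[4-methoxy-3,5-bis(3-methylbut-2-en-1-yl)phenyl]propanoate F5, the sense following that of aryl methyl ketones; the alkenes are not reduced.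
- Saponification (LiOH, THF/H2O) gives (R)-3-hydroxy-3-[4-methoxy-3,5-bis(3-methylbut-2-en-1-yl)phenyl]propanoic acid F6.
- Lactonisation through carboxyl activation (PhSO2Cl, pyridine, 0 °C) leaves the carbinol carbon untouched and gives 6 with retention.

Step 1. The stannane may transfer its allyl group partly through the γ-carbon, giving reverse-prenyl isomers, and the second coupling next to the first prenyl group may stall. The fallback sets out from 1 and returns at 3. It replaces cross-coupling by halogen–metal exchange and allylation of an arylcopper: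
- Aldehyde 1 is protected (ethylene glycol, TsOH, toluene, reflux with water removal) as 2-(3,5-dibromo-4-methoxyphenyl)-1,3-dioxolane F7.
- One round of Br/Li exchange, transmetalation and allylation (n-BuLi, THF, −78 °C; CuBr·SMe2; prenyl bromide) should give 2-[3-bromo-4-methoxy-5-(3-methylbut-2-en-1-yl)phenyl]-1,3-dioxolane F8, by attack at the unhindered CH2 terminus of the allyl bromide.
- A second identical round gives 2-[4-methoxy-3,5-bis(3-methylbut-2-en-1-yl)phenyl]-1,3-dioxolane F9.
- Mild acetal hydrolysis (1 M HCl, THF, rt) returns aldehyde 3.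

Further compounds
F1 | step 4 | methyl (R)-3-hydroxy-3-[4-methoxy-3,5-bis(3-methylbut-2-en-1-yl)phenyl]propanoate | COC(=O)C[C@@H](O)c1cc(CC=C(C)C)c(OC)c(CC=C(C)C)c1
F2 | step 4 | methyl (S)-3-[3,5-bis(methoxymethoxy)phenoxy]-3-[4-methoxy-3,5-bis(3-methylbut-2-en-1-yl)phenyl]propanoate | COC(=O)C[C@H](Oc1cc(OCOC)cc(OCOC)c1)c1cc(CC=C(C)C)c(OC)c(CC=C(C)C)c1
F3 | step 4 | (S)-3-[3,5-bis(methoxymethoxy)phenoxy]-3-[4-methoxy-3,5-bis(3-methylbut-2-en-1-yl)phenyl]propanoic acid | OC(=O)C[C@H](Oc1cc(OCOC)cc(OCOC)c1)c1cc(CC=C(C)C)c(OC)c(CC=C(C)C)c1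
F4 | step 2 | ethyl 3-[4-methoxy-3,5-bis(3-methylbut-2-en-1-yl)phenyl]-3-oxopropanoate | CCOC(=O)CC(=O)c1cc(CC=C(C)C)c(OC)c(CC=C(C)C)c1
F5 | step 2 | ethyl (R)-3-hydroxy-3-[4-methoxy-3,5-bis(3-methylbut-2-en-1-yl)phenyl]propanoate | CCOC(=O)C[C@@H](O)c1cc(CC=C(C)C)c(OC)c(CC=C(C)C)c1
F6 | step 2 | (R)-3-hydroxy-3-[4-methoxy-3,5-bis(3-methylbut-2-en-1-yl)phenyl]propanoic acid | OC(=O)C[C@@H](O)c1cc(CC=C(C)C)c(OC)c(CC=C(C)C)c1
F7 | step 1 | 2-(3,5-dibromo-4-methoxyphenyl)-1,3-dioxolane | COc1c(Br)cc(C2OCCO2)cc1Br
F8 | step 1 | 2-[3-bromo-4-methoxy-5-(3-methylbut-2-en-1-yl)phenyl]-1,3-dioxolane | COc1c(Br)cc(C2OCCO2)cc1CC=C(C)C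
F9 | step 1 | 2-[4-methoxy-3,5-bis(3-methylbut-2-en-1-yl)phenyl]-1,3-dioxolane | COc1c(CC=C(C)C)cc(C2OCCO2)cc1CC=C(C)C
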